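**Retrosynthet­ic overview**
1. Target 22 comes from its C3 benzoate 21. In 21 the cyclohexane bond C1'–C2' is disconnected together with C3'–Br and C4'–Cl, which leads back to the acyclic keto-allylsilane 19.
2. Enabling feature: the carbinol carbon C1' is homoallylic to a C3'=C4' alkene. Its oxygen lies 1,4-cis to the Cl on C4' and trans to the Br on C3'. C1' is bonded to the fully substituted oxane carbon C2, which carries O1, CH3 and C3. That neighbour steers the ketone face, and the new oxygen can relay the configuration across the ring.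
3. Ketone 19 comes from oxane thioester 10 and the zinc reagent of iodide 17 (ketone synthesis at C1'–C6').
4. The oxane ring comes from a 6-endo bromoetherification of diol monobenzoate 7. Compound 7 comes from asymmetric epoxidation of Z-dienol 5 followed by benzoate opening with inversion at the future C3.
5. Ring order: oxane first (step 6), cyclohexane last (step 14).

Key step: step 14

Remark on locants: oxane = O1, C2 (quaternary), C3 (CHO), C4, C5 (CHBr), C6 (CMe2). Cyclohexane = C1' (carbinol), C2' (CH2), C3' (CHBr), C4' (C(CH3)Cl), C5', C6'.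

**Step 1**
Reactants: 1 4-methylpent-3-en-1-ol
Product: 2 4-methylpent-3-enal
Conditions: TEMPO (10 mol%), PhI(OAc)2, CH2Cl2, 0 °C to rt
Reagents that add atoms: none
Why: The TEMPO/iodine(III) oxidation stops at the aldehyde under nearly neutral conditions, so the β,γ-alkene should not move into conjugation.

**Step 2**
Reactants: 2 4-methylpent-3-enal; 3 ethyl 2-[bis(2,2,2-trifluoroethoxy)phosphoryl]propanoate
Product: 4 ethyl (2Z)-2,6-dimethylhepta-2,5-dienoate
Conditions: KHMDS, 18-crown-6, THF, −78 °C
Reagents that add atoms: none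
Why: In the Still–Gennari olefination the electron-poor phosphonate eliminates under kinetic control, which should give the Z-trisubstituted enoate needed for a syn C2/C3 dioxygen pattern after anti opening of the epoxide.

**Step 3**
Reactants: 4 ethyl (2Z)-2,6-dimethylhepta-2,5-dienoate
Product: 5 (2Z)-2,6-dimethylhepta-2,5-dien-1-ol
Conditions: DIBAL-H (2.2 equiv), CH2Cl2, −78 °C; Rochelle salt
Reagents that add atoms: none
Why: DIBAL-H reduces the enoate in the 1,2-sense to the allylic alcohol without touching the alkene geometry.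

**Step 4**
Reactants: 5 (2Z)-2,6-dimethylhepta-2,5-dien-1-ol
Product: 6 [(2R,3S)-2-methyl-3-(3-methylbut-2-en-1-yl)oxiran-2-yl]methanol
Conditions: Ti(OiPr)4 (10 mol%), D-(−)-diisopropyl tartrate (12 mol%), t-BuOOH, 4 Å MS, CH2Cl2, −20 °C
Reagents that add atoms: tert-butyl hydroperoxide, CC(C)(C)OO
Why: In the Sharpless asymmetric epoxidation only the alkene next to the titanium-bound hydroxyl reacts, and D-(−)-tartrate should give the (2R) series (mirror image of the 2S series from L-(+)-tartrate), which fixes the future oxane C2–O bond and, through syn oxygen transfer, the neighbouring centre.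

**Step 5**
Reactants: 6 [(2R,3S)-2-methyl-3-(3-methylbut-2-en-1-yl)oxiran-2-yl]methanol
Product: 7 (2R,3R)-1,2-dihydroxy-2,6-dimethylhept-5-en-3-yl benzoate
Conditions: Ti(OiPr)4 (1.5 equiv), PhCO2H, CH2Cl2, rt
Reagents that add atoms: benzoic acid, O=C(O)c1ccccc1
Why: In the titanium-assisted opening of a 2,3-epoxy alcohol the chelated epoxide is attacked at the carbon remote from the carbinol with inversion, which sets the future C3 configuration, protects that oxygen and frees the tertiary hydroxyl with retention.

**Step 6**
Reactants: 7 (2R,3R)-1,2-dihydroxy-2,6-dimethylhept-5-en-3-yl benzoate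
Product: 8 (2R,3R,5R)-5-bromo-2-(hydroxymethyl)-2,6,6-trimethyloxan-3-yl benzoate
Conditions: 2,4,4,6-tetrabromocyclohexa-2,5-dienone (TBCO), MeNO2, 0 °C, dark
Reagents that add atoms: TBCO, O=C1C(Br)=CC(Br)(Br)C=C1Br
Why: In this bromoetherification the tertiary hydroxyl opens the bromonium ion at its tertiary carbon (6-endo, Markovnikov), and C5 should be set by a chair transition state with Br equatorial and the benzoate axial (anti to the axial C2 methyl, gauche to O1).

**Step 7**
Reactants: 8 (2R,3R,5R)-5-bromo-2-(hydroxymethyl)-2,6,6-trimethyloxan-3-yl benzoate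
Product: 9 (2S,3R,5R)-3-(benzoyloxy)-5-bromo-2,6,6-trimethyloxane-2-carboxylic acid
Conditions: TEMPO (20 mol%), PhI(OAc)2 (2.5 equiv), MeCN/H2O 1:1, rt
Reagents that add atoms: water, O
Why: The TEMPO/iodine(III) oxidation runs through the aldehyde hydrate to the acid, and C2 carries no hydrogen, so no centre can epimerise.

**Step 8**
Reactants: 9 (2S,3R,5R)-3-(benzoyloxy)-5-bromo-2,6,6-trimethyloxane-2-carboxylic acid
Product: 10 S-ethyl (2S,3R,5R)-3-(benzoyloxy)-5-bromo-2,6,6-trimethyloxane-2-carbothioate
Conditions: EtSH, DCC, DMAP (cat.), CH2Cl2, 0 °C to rt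
Reagents that add atoms: ethanethiol, CCS
Why: A Steglich-type thioesterification activates the acid without passing through an α-alkoxy acyl chloride, which could lose CO.

**Step 9**
Reactants: 11 but-2-yn-1-ol
Product: 12 (2E)-3-[dimethyl(phenyl)silyl]but-2-en-1-ol
Conditions: PhMe2SiH, PtCl2 (1 mol%), XPhos (2 mol%), THF, 50 °C
Reagents that add atoms: dimethylphenylsilane, C[SiH](C)c1ccccc1
Why: Platinum-catalysed syn hydrosilylation of a propargylic alcohol should place silicon on the alkyne carbon remote from the hydroxyl.

**Step 10**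
Reactants: 12 (2E)-3-[dimethyl(phenyl)silyl]but-2-en-1-ol; 13 triethyl orthoacetate
Product: 15 ethyl (±)-3-[dimethyl(phenyl)silyl]-3-methylpent-4-enoate, via mixed ketene acetal 14 (not isolated)
Conditions: EtCO2H (cat.), neat, 140 °C, EtOH distilled off
Reagents that add atoms: none
Why: In the Johnson–Claisen rearrangement the [3,3] shift forms the C–C bond at the silicon-bearing alkene carbon and gives the tertiary allylsilane, whose racemic centre does not matter because step 14 destroys it.

**Step 11**
Reactants: 15 ethyl (±)-3-[dimethyl(phenyl)silyl]-3-methylpent-4-enoate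
Product: 16 (±)-3-[dimethyl(phenyl)silyl]-3-methylpent-4-en-1-ol
Conditions: LiAlH4, Et2O, 0 °C
Reagents that add atoms: none
Why: Hydride reduction of the ester leaves the allylsilane untouched.

**Step 12**
Reactants: 16 (±)-3-[dimethyl(phenyl)silyl]-3-methylpent-4-en-1-ol
Product: 17 (±)-(5-iodo-3-methylpent-1-en-3-yl)dimethyl(phenyl)silane
Conditions: I2, PPh3, imidazole, CH2Cl2, 0 °C
Reagents that add atoms: iodine, II
Why: Appel-type iodination of a primary alcohol works here because iodine is bound as the phosphonium salt before the allylsilane is added, so no free electrophilic iodine meets the alkene.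

**Step 13**
Reactants: 10 S-ethyl (2S,3R,5R)-3-(benzoyloxy)-5-bromo-2,6,6-trimethyloxane-2-carbothioate; 17 (±)-(5-iodo-3-methylpent-1-en-3-yl)dimethyl(phenyl)silane
Product: 19 (2S,3R,5R)-5-bromo-2-{4-[dimethyl(phenyl)silyl]-4-methylhex-5-enoyl}-2,6,6-trimethyloxan-3-yl benzoate (both epimers at the silyl carbon), via alkylzinc iodide 18 (not isolated)
Conditions: 17, Zn dust (activated), THF, 40 °C; then 10, PdCl2(PPh3)2 (5 mol%), toluene, rt
Reagents that add atoms: none
Why: The Fukuyama coupling of the mild alkylzinc reagent with the acyl–palladium species stops at the ketone and should tolerate the benzoate, the hindered secondary bromide and the allylsilane.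

**Step 14**
Reactants: 19 (2S,3R,5R)-5-bromo-2-{4-[dimethyl(phenyl)silyl]-4-methylhex-5-enoyl}-2,6,6-trimethyloxan-3-yl benzoate
Product: 21 (2S,3R,5R)-5-bromo-2-[(1R,3S,4S)-3-bromo-4-chloro-1-hydroxy-4-methylcyclohexyl]-2,6,6-trimethyloxan-3-yl benzoate, via trichlorotitanium alkoxide 20 (not isolated)
Conditions: TiCl4 (1.2 equiv), 2,6-di-tert-butyl-4-methylpyridine, CH2Cl2, −78 °C; then NBS (1.05 equiv), −78 to −30 °C; pH 7 buffer
Reagents that add atoms: N-bromosuccinimide, O=C1CCC(=O)N1Br; titanium tetrachloride, Cl[Ti](Cl)(Cl)Cl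
Why: Proposed new method: TiCl4 binds the ketone of 19 and the unsubstituted CH2= terminus (C2') of the tertiary allylsilane attacks C1' (intramolecular Hosomi–Sakurai reaction; β-silyl cation at C3', then loss of PhMe2SiCl), which destroys the silicon-bearing centre so that both epimers of 19 converge on alkoxide 20, and NBS added to the same flask then forms a reversible bromonium ion on C3'=C4' that is opened at C4' by chloride from the Cl3Ti–O group. The closest known reaction types are the Lewis-acid cyclisation of allylsilanes onto ketones and the NBS/chlorotitanium alkoxide bromochlorination of allylic alcohols, in which a titanium-bound alkoxide hands over chloride; new are the one-flask coupling of the two and the relay from a homoallylic tertiary alkoxide. The cyclohexane is closed by C1'–C2' bond formation, 6-endo-trig at the alkene and exo at the carbonyl group, the 5-exo alternative through C3' being ruled out because it would leave a primary cation without β-silicon stabilisation. C1' is controlled by oxane C2: in both the polar Felkin–Anh and the Cornforth arrangement the nucleophile arrives away from the C2–O1 bond and past the C2 methyl group, which gives the (R) carbinol, while the five-ring chelate that would give the epimer is disfavoured because O1 sits between the two fully substituted carbons C2 and C6. C3' and C4' are controlled by C1': the axial O–TiCl3 shields its own face, so bromine sits on the opposite face and chloride reaches C4' from the oxygen face through a boat-like 1,4-bridged transition state, so that anti addition puts Br trans to Cl and Cl cis-1,4 to O. The step needs the diequatorial Markovnikov adduct instead of the diaxial adducts of a free BrCl addition, and the tether and reversibility should secure this, because diaxial adducts and any 7-oxabicyclo[2.2.1]heptane formed by O-capture keep Br antiperiplanar to the leaving group and re-ionise under TiCl4 whereas the diequatorial product does not, and the oxane C–O bonds and the C5 bromide should survive at low temperature with the hindered pyridine as proton trap.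

**Step 15**
Reactants: 21 (2S,3R,5R)-5-bromo-2-[(1R,3S,4S)-3-bromo-4-chloro-1-hydroxy-4-methylcyclohexyl]-2,6,6-trimethyloxan-3-yl benzoate
Product: 22 (2S,3R,5R)-5-bromo-2-[(1R,3S,4S)-3-bromo-4-chloro-1-hydroxy-4-methylcyclohexyl]-2,6,6-trimethyloxan-3-ol
Conditions: DIBAL-H (4 equiv), CH2Cl2, −78 °C; Rochelle salt
Reagents that add atoms: none
Why: Reductive cleavage of the hindered axial benzoate avoids base, so the tertiary chloride and both secondary bromides should stay in place.

**Compound list**
1 | 4-methylpent-3-en-1-ol | CC(C)=CCCO | starting material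
2 | 4-methylpent-3-enal | CC(C)=CCC=O | intermediate
3 | ethyl 2-[bis(2,2,2-trifluoroethoxy)phosphoryl]propanoate | CCOC(=O)C(C)P(=O)(OCC(F)(F)F)OCC(F)(F)F | starting material
4 | ethyl (2Z)-2,6-dimethylhepta-2,5-dienoate | CCOC(=O)/C(C)=C\CC=C(C)C | intermediate
5 | (2Z)-2,6-dimethylhepta-2,5-dien-1-ol | OC/C(C)=C\CC=C(C)C | intermediate
6 | [(2R,3S)-2-methyl-3-(3-methylbut-2-en-1-yl)oxiran-2-yl]methanol | OC[C@@]1(C)O[C@H]1CC=C(C)C | intermediate
7 | (2R,3R)-1,2-dihydroxy-2,6-dimethylhept-5-en-3-yl benzoate | OC[C@@](C)(O)[C@H](OC(=O)c1ccccc1)CC=C(C)C | intermediate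
8 | (2R,3R,5R)-5-bromo-2-(hydroxymethyl)-2,6,6-trimethyloxan-3-yl benzoate | CC1(C)O[C@](C)(CO)[C@H](OC(=O)c2ccccc2)C[C@H]1Br | intermediate
9 | (2S,3R,5R)-3-(benzoyloxy)-5-bromo-2,6,6-trimethyloxane-2-carboxylic acid | CC1(C)O[C@](C)(C(=O)O)[C@H](OC(=O)c2ccccc2)C[C@H]1Br | intermediate
10 | S-ethyl (2S,3R,5R)-3-(benzoyloxy)-5-bromo-2,6,6-trimethyloxane-2-carbothioate | CC1(C)O[C@](C)(C(=O)SCC)[C@H](OC(=O)c2ccccc2)C[C@H]1Br | intermediate
11 | but-2-yn-1-ol | CC#CCO | starting material
12 | (2E)-3-[dimethyl(phenyl)silyl]but-2-en-1-ol | OC/C=C(\C)[Si](C)(C)c1ccccc1 | intermediate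
13 | triethyl orthoacetate | CCOC(C)(OCC)OCC | starting material
14 | mixed ketene acetal, 1-ethoxyvinyl (2E)-3-silylbut-2-enyl ether | C=C(OCC)OC/C=C(\C)[Si](C)(C)c1ccccc1 | intermediate
15 | ethyl (±)-3-[dimethyl(phenyl)silyl]-3-methylpent-4-enoate | CCOC(=O)CC(C)(C=C)[Si](C)(C)c1ccccc1 | intermediate
16 | (±)-3-[dimethyl(phenyl)silyl]-3-methylpent-4-en-1-ol | OCCC(C)(C=C)[Si](C)(C)c1ccccc1 | intermediate
17 | (±)-(5-iodo-3-methylpent-1-en-3-yl)dimethyl(phenyl)silane | ICCC(C)(C=C)[Si](C)(C)c1ccccc1 | intermediate
18 | {3-[dimethyl(phenyl)silyl]-3-methylpent-4-en-1-yl}zinc iodide | I[Zn]CCC(C)(C=C)[Si](C)(C)c1ccccc1 | intermediate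
19 | (2S,3R,5R)-5-bromo-2-{4-[dimethyl(phenyl)silyl]-4-methylhex-5-enoyl}-2,6,6-trimethyloxan-3-yl benzoate, both epimers at the silyl carbon | CC1(C)O[C@](C)(C(=O)CCC(C)(C=C)[Si](C)(C)c2ccccc2)[C@H](OC(=O)c2ccccc2)C[C@H]1Br | intermediate
20 | trichlorotitanium (1R)-4-methyl-1-(oxan-2-yl)cyclohex-3-en-1-olate of the benzoate series | CC1(C)O[C@](C)([C@@]2(O[Ti](Cl)(Cl)Cl)CCC(C)=CC2)[C@H](OC(=O)c3ccccc3)C[C@H]1Br | intermediate
21 | (2S,3R,5R)-5-bromo-2-[(1R,3S,4S)-3-bromo-4-chloro-1-hydroxy-4-methylcyclohexyl]-2,6,6-trimethyloxan-3-yl benzoate | CC1(C)O[C@](C)([C@@]2(O)CC[C@](C)(Cl)[C@@H](Br)C2)[C@H](OC(=O)c3ccccc3)C[C@H]1Br | intermediate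
22 | (2S,3R,5R)-5-bromo-2-[(1R,3S,4S)-3-bromo-4-chloro-1-hydroxy-4-methylcyclohexyl]-2,6,6-trimethyloxan-3-ol | CC1(C)O[C@](C)([C@@]2(O)CC[C@](C)(Cl)[C@@H](Br)C2)[C@H](O)C[C@H]1Br | target

**Step count**
Total step count: 15.
Longest linear sequence: 11 (steps 1–8, 13, 14, 15). Steps 9–12 run in parallel.

**Steps most likely to fail**

**1. Step 14 (Proposed new method).**
- What may go wrong:
  - chelation through O1 may reverse the ketone facial selectivity;
  - free BrCl may open the bromonium ion in the diaxial sense and give the wrong relative configuration at C3'/C4';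
  - the tertiary alkoxide or the oxane C6–O1 bond may ionise under TiCl4.
- Fallback with known chemistry, from 19 back to 21, in three stages:
  - The cyclisation is run alone with the monodentate Lewis acid BF3·OEt2 in CH2Cl2 at −78 °C and worked up to give the cyclohexenol F1.
  - NBS in MeCN then brings about bromoetherification. Only the bromonium ion anti to the C1' hydroxyl can be captured, at C4', which gives the bromo 7-oxabicyclo[2.2.1]heptane F2 with Br anti to the oxygen bridge.
  - Lewis-acid ether cleavage with TiCl4 (or BCl3) in CH2Cl2 at −78 °C reopens the strained C4'–O bond with participation of the antiperiplanar bromine. Chloride should therefore enter with overall retention and give 21.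

**2. Step 6.**
- What may go wrong:
  - 5-exo closure to the oxolane may compete with 6-endo closure;
  - facial selectivity at the alkene may be poor, because the two C2 substituents are of similar size;
  - the primary hydroxyl may take part.
- Fallback, from 7 back to 8: the ring is closed under thermodynamic control by reversible oxymercuration. Hg(O2CCF3)2 in MeNO2, followed by aqueous KBr, should give the oxanyl mercury bromide F3 with mercury equatorial. Ionic bromodemercuration (Br2, pyridine, dark), which proceeds with retention, then gives 8.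

**3. Step 13.**
- What may go wrong:
  - oxidative addition or transmetallation may be slow at the thioester next to the quaternary C2;
  - the zinc reagent may be protonated or may homocouple.
- Fallback, from 8 back to 19, in three stages:
  - 8 is oxidised only to the non-enolisable aldehyde F4 (Dess–Martin periodinane).
  - Iodide 17 is converted with t-BuLi at −78 °C into the alkyllithium F5, which is transmetallated with CeCl3 and added to F4 at −78 °C. The aldehyde should react well before the benzoate, giving the secondary alcohol F6 as a mixture of carbinol epimers.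
  - Dess–Martin oxidation of F6 gives 19.

**Further compounds**
F1 | step 14 | (2S,3R,5R)-5-bromo-2-[(1R)-1-hydroxy-4-methylcyclohex-3-en-1-yl]-2,6,6-trimethyloxan-3-yl benzoate | CC1(C)O[C@](C)([C@@]2(O)CCC(C)=CC2)[C@H](OC(=O)c3ccccc3)C[C@H]1Br
F2 | step 14 | (2S,3R,5R)-5-bromo-2-(3-bromo-4-methyl-7-oxabicyclo[2.2.1]heptan-1-yl)-2,6,6-trimethyloxan-3-yl benzoate, Br anti to the oxygen bridge | CC1(C)O[C@](C)([C@@]23CC[C@](C)(O3)[C@@H](Br)C2)[C@H](OC(=O)c4ccccc4)C[C@H]1Br
F3 | step 6 | [(3R,5R,6R)-5-(benzoyloxy)-6-(hydroxymethyl)-2,2,6-trimethyloxan-3-yl]mercury bromide, mercury in the place of the C5 bromine of 8 | CC1(C)O[C@](C)(CO)[C@H](OC(=O)c2ccccc2)C[C@H]1[Hg]Br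
F4 | step 13 | (2S,3R,5R)-5-bromo-2-formyl-2,6,6-trimethyloxan-3-yl benzoate | CC1(C)O[C@](C)(C=O)[C@H](OC(=O)c2ccccc2)C[C@H]1Br
F5 | step 13 | {3-[dimethyl(phenyl)silyl]-3-methylpent-4-en-1-yl}lithium | [Li]CCC(C)(C=C)[Si](C)(C)c1ccccc1
F6 | step 13 | (2R,3R,5R)-5-bromo-2-{4-[dimethyl(phenyl)silyl]-1-hydroxy-4-methylhex-5-en-1-yl}-2,6,6-trimethyloxan-3-yl benzoate, epimer mixture in the side chain | CC1(C)O[C@](C)(C(O)CCC(C)(C=C)[Si](C)(C)c2ccccc2)[C@H](OC(=O)c3ccccc3)C[C@H]1Br
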